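The oxocene is disconnected to a six-membered 2-methylene-4-vinyl-1,3-dioxane. The key step exploits the γ,δ-unsaturated array O1–C2–C3–C4–C5=C6 of the eight-membered ring and the 1,3-relation of C6 and C8. In one flask the acetate carbonyl oxygen of an epoxy acetate opens the silyl-activated epoxide at C8 (O1–C8 bond, inversion), the dioxanylium ion is deprotonated to the ketene acetal, and a Claisen ring expansion forges C3–C4 and the Z-C5=C6 olefin, giving the oxocinone. The precursor is acyclic: (R)-1-[(2S,3S)-3-allyloxiran-2-yl]but-3-en-2-yl acetate. Ethyl is then added by alkylidenation and ionic hydrogenation, and bromide and acetate by two late inversions.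

Key step: step 5

Remark: locants follow the oxocene numbering O1, C2 (CHEt), C3 (CHBr), C4, C5=C6, C7, C8, side chain C9 (CHOAc) to C14, for all intermediates; the target is (2R,3S,5Z,8R,9R) with a 3E enyne; the L-fructose-derived Shi ketone is taken as commercially available.

Step 1
Reactants: 1 acrolein; 2 allenylboronic acid pinacol ester
Product: 4 (R)-hex-1-en-5-yn-3-ol, via pinacol borate 3 (not isolated)
Conditions: (R)-TRIP phosphoric acid [(R)-3,3′-bis(2,4,6-triisopropylphenyl)-1,1′-binaphthyl-2,2′-diyl hydrogen phosphate] (5 mol %), 4 Å MS, PhMe, −20 °C; aq. NaHCO3 work-up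
Reagents that add atoms: none
Why: Brønsted-acid-catalysed propargylboration (SE2′ through a six-membered chair) should add the propargyl group to the Re face of the aldehyde, which the (R)-acid is expected to expose by analogy with other enals, giving the (R)-carbinol; this centre is destroyed in step 5, so a moderate enantiomeric excess only costs material.

Step 2
Reactants: 4 (R)-hex-1-en-5-yn-3-ol
Product: 5 (R)-hex-1-en-5-yn-3-yl acetate
Conditions: Ac2O, Et3N, DMAP (cat.), CH2Cl2, 0 °C → rt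
Reagents that add atoms: acetic anhydride CC(=O)OC(C)=O
Why: DMAP-catalysed acylation installs the acetate whose methyl carbon, carbonyl carbon and carbonyl oxygen become C3, C2 and O1; no stereocentre is touched.

Step 3
Reactants: 5 (R)-hex-1-en-5-yn-3-yl acetate; 6 allyl bromide
Product: 8 (3R,5E)-nona-1,5,8-trien-3-yl acetate, via alkenylzirconocene chloride 7 (not isolated)
Conditions: Cp2Zr(H)Cl (1.1 equiv), THF, 0 °C → rt; then CuCl (10 mol %), allyl bromide, rt
Reagents that add atoms: none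
Why: Hydrozirconation (syn addition, zirconium at the terminus, alkyne much faster than the vinyl group or the ester) followed by zirconium-to-copper transmetalation and allylation with retention should give the (E)-1,4-diene.

Step 4
Reactants: 8 (3R,5E)-nona-1,5,8-trien-3-yl acetate
Product: 9 (R)-1-[(2S,3S)-3-allyloxiran-2-yl]but-3-en-2-yl acetate
Conditions: L-fructose-derived Shi ketone (1,2:4,5-di-O-isopropylidene-β-L-erythro-2,3-hexodiulo-2,6-pyranose, 30 mol %), KHSO5 (Oxone), K2CO3, n-Bu4NHSO4, MeCN/(MeO)2CH2/aq. buffer pH 10.5, 0 °C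
Reagents that add atoms: potassium peroxymonosulfate OOS(=O)(=O)[O-].[K+]
Why: Shi epoxidation: the chiral dioxirane epoxidises the trans-disubstituted olefin through a spiro transition state far faster than the two monosubstituted olefins, and the L-fructose-derived ketone should give the (S,S)-epoxide (reagent control), which fixes C8 and C9.

Step 5
Reactants: 9 (R)-1-[(2S,3S)-3-allyloxiran-2-yl]but-3-en-2-yl acetate
Product: 12 (8R,Z)-8-[(S)-1-(tert-butyldimethylsilyloxy)but-3-en-1-yl]-3,4,7,8-tetrahydro-2H-oxocin-2-one, via dioxanylium triflate 10 (not isolated), via ketene acetal 11 (not isolated)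
Conditions: TBSOTf (1.0 equiv), i-Pr2NEt (5 equiv), PhMe, −78 → 0 °C; then 130 °C (sealed tube)
Reagents that add atoms: tert-butyldimethylsilyl triflate CC(C)(C)[Si](C)(C)OS(=O)(=O)C(F)(F)F
Why: Proposed new method: the silyl triflate activates the epoxide, the acetate carbonyl oxygen opens it at C8 with inversion to give the 1,3-dioxan-2-ylium triflate 10 (O1–C8 bond, C9–O kept as its TBS ether), Hünig's base removes a proton from the 2-methyl group to give the 2-methylene-1,3-dioxane 11, and on heating 11 undergoes a [3,3]-sigmatropic (Claisen) shift that forms C3–C4, breaks C6–O and turns the former alkoxy oxygen on C6 into the lactone carbonyl oxygen. The closest known reactions are the acid-induced rearrangement of epoxy esters to bicyclic orthoesters through the same dioxanylium ions, the deprotonation of dialkoxycarbenium salts to ketene acetals, and the Claisen ring expansion of 2-methylene-4-vinyl-1,3-dioxanes to eight-membered lactones; their merger in one flask is new. The transient dioxane closes by 6-exo-tet opening of the epoxide, and the oxocinone forms by two-atom ring expansion (six to eight) through a chair-like transition state with the vinyl group axial, which can only deliver the Z-C5=C6 olefin. C8 is set by stereospecific inversion of the (S)-epoxide carbon, so its configuration derives from the Shi epoxidation, the C6 carbinol centre is consumed, and C3 is not yet stereogenic. The step needs silylation of the epoxide in preference to enolisation of the allylic acetate (which would lead to an Ireland–Claisen product with an E olefin), attack at C8 and not at C9, and deprotonation at the 2-methyl group before the cation ionises at allylic C6. One equivalent of silyl triflate at −78 °C, the higher basicity of the epoxide oxygen, the six- versus seven-membered ring choice and the trans-4,6 relation in 11 (vinyl axial, bulky side chain equatorial) should secure this.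

Step 6
Reactants: 12 (8R,Z)-8-[(S)-1-(tert-butyldimethylsilyloxy)but-3-en-1-yl]-3,4,7,8-tetrahydro-2H-oxocin-2-one
Product: 15 (3R,8R,Z)-8-[(S)-1-(tert-butyldimethylsilyloxy)but-3-en-1-yl]-3-(triethylsilyloxy)-3,4,7,8-tetrahydro-2H-oxocin-2-one, via potassium enolate 13 (not isolated), via potassium alkoxide 14 (not isolated)
Conditions: KN(SiMe3)2, THF, −78 °C; (+)-(camphorsulfonyl)oxaziridine, −78 °C; then Et3SiCl, −78 → 0 °C
Reagents that add atoms: (+)-(camphorsulfonyl)oxaziridine CC1(C)C2CCC13CS(=O)(=O)N4OC34C2; chlorotriethylsilane CC[Si](Cl)(CC)CC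
Why: Davis enolate hydroxylation: the potassium enolate should be oxidised on its exposed face, placing the new C–O bond cis to the C8 side chain (3R), the camphor-derived oxaziridine being chosen as the expected matched reagent and because its imine by-product does not trap the alkoxide, which is then silylated in the same flask.

Step 7
Reactants: 15 (3R,8R,Z)-8-[(S)-1-(tert-butyldimethylsilyloxy)but-3-en-1-yl]-3-(triethylsilyloxy)-3,4,7,8-tetrahydro-2H-oxocin-2-one
Product: 16 (2Z,3R,5Z,8R)-8-[(S)-1-(tert-butyldimethylsilyloxy)but-3-en-1-yl]-2-ethylidene-3-(triethylsilyloxy)-3,4,7,8-tetrahydro-2H-oxocine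
Conditions: CH3CHBr2, Zn, TiCl4, TMEDA, PbCl2 (cat.), THF, 0 °C → rt
Reagents that add atoms: 1,1-dibromoethane CC(Br)Br
Why: Takai–Utimoto alkylidenation (a gem-dimetallic ethylidene species adds to the lactone carbonyl and eliminates metal oxide) should give the Z enol ether; its geometry is of no consequence because the olefin is reduced next, and silyl ethers and isolated olefins are inert.

Step 8
Reactants: 16 (2Z,3R,5Z,8R)-8-[(S)-1-(tert-butyldimethylsilyloxy)but-3-en-1-yl]-2-ethylidene-3-(triethylsilyloxy)-3,4,7,8-tetrahydro-2H-oxocine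
Product: 18 (2R,3R,5Z,8R)-8-[(S)-1-(tert-butyldimethylsilyloxy)but-3-en-1-yl]-2-ethyl-3,4,7,8-tetrahydro-2H-oxocin-3-ol, via triethylsilyl ether 17 (not isolated)
Conditions: Et3SiH (5 equiv), CF3CO2H (3 equiv), CH2Cl2, −78 → −20 °C; then MeOH, 0 °C
Reagents that add atoms: none
Why: Ionic hydrogenation: protonation of the enol ether at its exocyclic carbon gives the ring oxocarbenium ion, which triethylsilane should reduce anti to the C3–O bond (polar Felkin–Anh) and on the face that places ethyl cis to the C8 substituent, setting (2R); methanol in the acidic medium then cleaves the triethylsilyl ether, which is far more labile than the secondary TBS ether.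

Step 9
Reactants: 18 (2R,3R,5Z,8R)-8-[(S)-1-(tert-butyldimethylsilyloxy)but-3-en-1-yl]-2-ethyl-3,4,7,8-tetrahydro-2H-oxocin-3-ol; 19 (E)-crotonaldehyde
Product: 20 (2E,5S)-5-(tert-butyldimethylsilyloxy)-5-[(2R,5Z,7R,8R)-8-ethyl-7-hydroxy-3,6,7,8-tetrahydro-2H-oxocin-2-yl]pent-2-enal
Conditions: crotonaldehyde (5 equiv), second-generation Hoveyda–Grubbs catalyst RuCl2(=CH-C6H4-2-O-i-Pr)(H2IMes) (5 mol %), CH2Cl2, 40 °C
Reagents that add atoms: none
Why: Olefin cross-metathesis of the terminal homoallylic olefin with the electron-poor partner crotonaldehyde should give the (E)-enal, the disubstituted ring olefin being far less reactive than the terminal one.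

Step 10
Reactants: 20 (2E,5S)-5-(tert-butyldimethylsilyloxy)-5-[(2R,5Z,7R,8R)-8-ethyl-7-hydroxy-3,6,7,8-tetrahydro-2H-oxocin-2-yl]pent-2-enal
Product: 21 (2R,3R,5Z,8R)-8-[(1S,3E)-1-(tert-butyldimethylsilyloxy)hex-3-en-5-yn-1-yl]-2-ethyl-3,4,7,8-tetrahydro-2H-oxocin-3-ol
Conditions: Me3SiCHN2, LiN(i-Pr)2 (2.5 equiv each), THF, −78 → 0 °C
Reagents that add atoms: trimethylsilyldiazomethane C[Si](C)(C)C=[N+]=[N-]
Why: Colvin homologation: lithiated trimethylsilyldiazomethane adds to the aldehyde, Peterson-type elimination and loss of N2 give an alkylidene carbene, and a 1,2-hydrogen shift delivers the terminal alkyne without touching the E olefin; the extra base covers the free hydroxyl.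

Step 11
Reactants: 21 (2R,3R,5Z,8R)-8-[(1S,3E)-1-(tert-butyldimethylsilyloxy)hex-3-en-5-yn-1-yl]-2-ethyl-3,4,7,8-tetrahydro-2H-oxocin-3-ol
Product: 22 (2R,3S,5Z,8R)-3-bromo-8-[(1S,3E)-1-(tert-butyldimethylsilyloxy)hex-3-en-5-yn-1-yl]-2-ethyl-3,4,7,8-tetrahydro-2H-oxocine
Conditions: CBr4, (n-C8H17)3P, PhMe, 70 °C
Reagents that add atoms: carbon tetrabromide BrC(Br)(Br)Br
Why: Appel-type bromination: the alkoxyphosphonium ion is displaced by bromide in an SN2 reaction with inversion, turning the (3R)-alcohol into the (3S)-bromide trans to the ethyl group.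

Step 12
Reactants: 22 (2R,3S,5Z,8R)-3-bromo-8-[(1S,3E)-1-(tert-butyldimethylsilyloxy)hex-3-en-5-yn-1-yl]-2-ethyl-3,4,7,8-tetrahydro-2H-oxocine
Product: 23 (2R,3S,5Z,8R)-3-bromo-2-ethyl-8-[(1S,3E)-1-hydroxyhex-3-en-5-yn-1-yl]-3,4,7,8-tetrahydro-2H-oxocine
Conditions: HF·pyridine, pyridine, THF, 0 °C → rt
Reagents that add atoms: none
Why: Fluoride-mediated cleavage of the TBS ether under buffered, non-basic conditions that should leave the secondary bromide and the enyne untouched.

Step 13
Reactants: 23 (2R,3S,5Z,8R)-3-bromo-2-ethyl-8-[(1S,3E)-1-hydroxyhex-3-en-5-yn-1-yl]-3,4,7,8-tetrahydro-2H-oxocine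
Product: 24 (2R,3S,5Z,8R)-8-[(1R,3E)-1-acetoxyhex-3-en-5-yn-1-yl]-3-bromo-2-ethyl-3,4,7,8-tetrahydro-2H-oxocine
Conditions: AcOH, PPh3, DIAD, PhMe, 0 °C → rt
Reagents that add atoms: acetic acid CC(=O)O
Why: Mitsunobu esterification: acetate displaces the alkoxyphosphonium group at C9 with inversion (S to R), which corrects the C9 configuration delivered by the trans-epoxide and installs the acetate in one operation.

Compound list

1 | acrolein | C=CC=O | starting material
2 | allenylboronic acid pinacol ester | C=C=CB1OC(C)(C)C(C)(C)O1 | starting material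
3 | (R)-2-(hex-1-en-5-yn-3-yloxy)-4,4,5,5-tetramethyl-1,3,2-dioxaborolane | C=C[C@H](OB1OC(C)(C)C(C)(C)O1)CC#C | intermediate
4 | (R)-hex-1-en-5-yn-3-ol | C=C[C@H](O)CC#C | intermediate
5 | (R)-hex-1-en-5-yn-3-yl acetate | C=C[C@H](OC(C)=O)CC#C | intermediate
6 | allyl bromide | C=CCBr | starting material
7 | chlorobis(cyclopentadienyl)[(1E,4R)-4-acetoxyhexa-1,5-dien-1-yl]zirconium | C=C[C@H](OC(C)=O)C/C=C/[Zr](Cl)(C1C=CC=C1)C1C=CC=C1 | intermediate
8 | (3R,5E)-nona-1,5,8-trien-3-yl acetate | C=C[C@H](OC(C)=O)C/C=C/CC=C | intermediate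
9 | (R)-1-[(2S,3S)-3-allyloxiran-2-yl]but-3-en-2-yl acetate | C=C[C@H](OC(C)=O)C[C@@H]1O[C@H]1CC=C | intermediate
10 | (4R,6R)-4-[(S)-1-(tert-butyldimethylsilyloxy)but-3-en-1-yl]-2-methyl-6-vinyl-1,3-dioxan-2-ylium triflate | CC1=[O+][C@@H](C=C)C[C@@H](O1)[C@@H](O[Si](C)(C)C(C)(C)C)CC=C.[O-]S(=O)(=O)C(F)(F)F | intermediate
11 | (4R,6R)-4-[(S)-1-(tert-butyldimethylsilyloxy)but-3-en-1-yl]-2-methylene-6-vinyl-1,3-dioxane | C=C1O[C@@H](C=C)C[C@@H](O1)[C@@H](O[Si](C)(C)C(C)(C)C)CC=C | intermediate
12 | (8R,Z)-8-[(S)-1-(tert-butyldimethylsilyloxy)but-3-en-1-yl]-3,4,7,8-tetrahydro-2H-oxocin-2-one | C=CC[C@H](O[Si](C)(C)C(C)(C)C)[C@H]1C/C=C\CCC(=O)O1 | intermediate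
13 | potassium enolate of 12 | C=CC[C@H](O[Si](C)(C)C(C)(C)C)[C@H]1C/C=C\C/C=C(\O1)[O-].[K+] | intermediate
14 | potassium (3R,8R,Z)-8-[(S)-1-(tert-butyldimethylsilyloxy)but-3-en-1-yl]-2-oxo-3,4,7,8-tetrahydro-2H-oxocin-3-olate | C=CC[C@H](O[Si](C)(C)C(C)(C)C)[C@H]1C/C=C\C[C@@H]([O-])C(=O)O1.[K+] | intermediate
15 | (3R,8R,Z)-8-[(S)-1-(tert-butyldimethylsilyloxy)but-3-en-1-yl]-3-(triethylsilyloxy)-3,4,7,8-tetrahydro-2H-oxocin-2-one | C=CC[C@H](O[Si](C)(C)C(C)(C)C)[C@H]1C/C=C\C[C@@H](O[Si](CC)(CC)CC)C(=O)O1 | intermediate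
16 | (2Z,3R,5Z,8R)-8-[(S)-1-(tert-butyldimethylsilyloxy)but-3-en-1-yl]-2-ethylidene-3-(triethylsilyloxy)-3,4,7,8-tetrahydro-2H-oxocine | C=CC[C@H](O[Si](C)(C)C(C)(C)C)[C@H]1C/C=C\C[C@@H](O[Si](CC)(CC)CC)/C(=C/C)O1 | intermediate
17 | (2R,3R,5Z,8R)-8-[(S)-1-(tert-butyldimethylsilyloxy)but-3-en-1-yl]-2-ethyl-3-(triethylsilyloxy)-3,4,7,8-tetrahydro-2H-oxocine | C=CC[C@H](O[Si](C)(C)C(C)(C)C)[C@H]1C/C=C\C[C@@H](O[Si](CC)(CC)CC)[C@@H](CC)O1 | intermediate
18 | (2R,3R,5Z,8R)-8-[(S)-1-(tert-butyldimethylsilyloxy)but-3-en-1-yl]-2-ethyl-3,4,7,8-tetrahydro-2H-oxocin-3-ol | C=CC[C@H](O[Si](C)(C)C(C)(C)C)[C@H]1C/C=C\C[C@@H](O)[C@@H](CC)O1 | intermediate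
19 | (E)-crotonaldehyde | C/C=C/C=O | starting material
20 | (2E,5S)-5-(tert-butyldimethylsilyloxy)-5-[(2R,5Z,7R,8R)-8-ethyl-7-hydroxy-3,6,7,8-tetrahydro-2H-oxocin-2-yl]pent-2-enal | O=C/C=C/C[C@H](O[Si](C)(C)C(C)(C)C)[C@H]1C/C=C\C[C@@H](O)[C@@H](CC)O1 | intermediate
21 | (2R,3R,5Z,8R)-8-[(1S,3E)-1-(tert-butyldimethylsilyloxy)hex-3-en-5-yn-1-yl]-2-ethyl-3,4,7,8-tetrahydro-2H-oxocin-3-ol | C#C/C=C/C[C@H](O[Si](C)(C)C(C)(C)C)[C@H]1C/C=C\C[C@@H](O)[C@@H](CC)O1 | intermediate
22 | (2R,3S,5Z,8R)-3-bromo-8-[(1S,3E)-1-(tert-butyldimethylsilyloxy)hex-3-en-5-yn-1-yl]-2-ethyl-3,4,7,8-tetrahydro-2H-oxocine | C#C/C=C/C[C@H](O[Si](C)(C)C(C)(C)C)[C@H]1C/C=C\C[C@H](Br)[C@@H](CC)O1 | intermediate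
23 | (2R,3S,5Z,8R)-3-bromo-2-ethyl-8-[(1S,3E)-1-hydroxyhex-3-en-5-yn-1-yl]-3,4,7,8-tetrahydro-2H-oxocine | C#C/C=C/C[C@H](O)[C@H]1C/C=C\C[C@H](Br)[C@@H](CC)O1 | intermediate
24 | (2R,3S,5Z,8R)-8-[(1R,3E)-1-acetoxyhex-3-en-5-yn-1-yl]-3-bromo-2-ethyl-3,4,7,8-tetrahydro-2H-oxocine | C#C/C=C/C[C@@H](OC(C)=O)[C@H]1C/C=C\C[C@H](Br)[C@@H](CC)O1 | target

Total step count: 13. Longest linear sequence: 13 steps (the route is linear).

Steps most likely to fail

Step 5 (Proposed new method). The cascade may leave its path in three ways. The acetate may be enolised and silylated instead of the epoxide (Ireland–Claisen of the acyclic ester, E olefin). The silyl-activated epoxide may eliminate to an allylic silyl ether. The dioxanylium ion may ionise or eliminate at allylic C6 before it is deprotonated. The fallback uses known reactions only, sets out from 9 and returns at 12. Methanolysis of 9 (K2CO3, MeOH, 0 °C) gives the epoxy alcohol (R)-1-[(2S,3S)-3-allyloxiran-2-yl]but-3-en-2-ol F1. Boc2O and DMAP convert it into the tert-butyl carbonate F2. BF3·OEt2 at −40 °C induces the established carbonate-participating epoxide opening (6-exo, inversion at C8, loss of 2-methylpropene) to the cyclic carbonate (4R,6R)-4-[(S)-1-hydroxybut-3-en-1-yl]-6-vinyl-1,3-dioxan-2-one F3. TBSOTf and 2,6-lutidine give the silyl ether F4. Methylenation of F4 with Cp2TiMe2 in PhMe at 110 °C generates ketene acetal 11, which rearranges in the same flask to lactone 12.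

Step 8. Hydride delivery to the oxocarbenium ion may show poor facial selectivity, because the C3 silyloxy group and the ring conformation need not reinforce each other, or a 1,2-hydride shift from C3 may compete. The fallback replaces the ionic reduction by a radical reduction of a mixed thioketal, sets out from 15 and returns at 17. Thionation of 15 with Lawesson's reagent (PhMe, 110 °C) gives the thionolactone F8. Addition of EtLi at −78 °C and trapping of the thiolate with MeI gives the 2-ethyl-2-(methylthio) ketal F9 as a mixture at C2. Ph3SnH with AIBN in PhMe at 110 °C replaces the methylthio group by hydrogen through the C2 radical, a process expected to favour the 2,8-cis ether 17. Compound 17 is then desilylated at C3 as in the second stage of step 8.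

Step 6. The oxidant may approach the wrong face of the enolate and give mainly the C3 epimer. The fallback corrects the centre by SN2 inversion, sets out from 12 and returns at 15. Hydroxylation of 12 without silyl trapping would give the (3S)-hydroxy lactone F5. Tf2O and 2,6-lutidine give its triflate F6. Displacement with n-Bu4NNO2 (Lattrell–Dax inversion) and hydrolysis of the nitrite ester on work-up give the (3R)-hydroxy lactone F7. Et3SiCl and imidazole convert F7 into 15.

Further compounds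

F1 | step 5 | (R)-1-[(2S,3S)-3-allyloxiran-2-yl]but-3-en-2-ol | C=C[C@H](O)C[C@@H]1O[C@H]1CC=C
F2 | step 5 | (R)-1-[(2S,3S)-3-allyloxiran-2-yl]but-3-en-2-yl tert-butyl carbonate | C=C[C@H](OC(=O)OC(C)(C)C)C[C@@H]1O[C@H]1CC=C
F3 | step 5 | (4R,6R)-4-[(S)-1-hydroxybut-3-en-1-yl]-6-vinyl-1,3-dioxan-2-one | O=C1O[C@@H](C=C)C[C@@H](O1)[C@@H](O)CC=C
F4 | step 5 | (4R,6R)-4-[(S)-1-(tert-butyldimethylsilyloxy)but-3-en-1-yl]-6-vinyl-1,3-dioxan-2-one | O=C1O[C@@H](C=C)C[C@@H](O1)[C@@H](O[Si](C)(C)C(C)(C)C)CC=C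
F5 | step 6 | (3S,8R,Z)-8-[(S)-1-(tert-butyldimethylsilyloxy)but-3-en-1-yl]-3-hydroxy-3,4,7,8-tetrahydro-2H-oxocin-2-one | C=CC[C@H](O[Si](C)(C)C(C)(C)C)[C@H]1C/C=C\C[C@H](O)C(=O)O1
F6 | step 6 | (3S,8R,Z)-8-[(S)-1-(tert-butyldimethylsilyloxy)but-3-en-1-yl]-2-oxo-3,4,7,8-tetrahydro-2H-oxocin-3-yl triflate | C=CC[C@H](O[Si](C)(C)C(C)(C)C)[C@H]1C/C=C\C[C@H](OS(=O)(=O)C(F)(F)F)C(=O)O1
F7 | step 6 | (3R,8R,Z)-8-[(S)-1-(tert-butyldimethylsilyloxy)but-3-en-1-yl]-3-hydroxy-3,4,7,8-tetrahydro-2H-oxocin-2-one | C=CC[C@H](O[Si](C)(C)C(C)(C)C)[C@H]1C/C=C\C[C@@H](O)C(=O)O1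
F8 | step 8 | (3R,8R,Z)-8-[(S)-1-(tert-butyldimethylsilyloxy)but-3-en-1-yl]-3-(triethylsilyloxy)-3,4,7,8-tetrahydro-2H-oxocine-2-thione | C=CC[C@H](O[Si](C)(C)C(C)(C)C)[C@H]1C/C=C\C[C@@H](O[Si](CC)(CC)CC)C(=S)O1
F9 | step 8 | (3R,5Z,8R)-8-[(S)-1-(tert-butyldimethylsilyloxy)but-3-en-1-yl]-2-ethyl-2-(methylthio)-3-(triethylsilyloxy)-3,4,7,8-tetrahydro-2H-oxocine (mixture at C2) | C=CC[C@H](O[Si](C)(C)C(C)(C)C)[C@H]1C/C=C\C[C@@H](O[Si](CC)(CC)CC)C(CC)(SC)O1
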